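The plan rests on ring B of half 1 (the 6-methyl-7,4'-dimethoxyflavone). C3' holds C8'' of half 2 (the apigenin unit) and its neighbour C4' holds OMe, so these two are read as the carbons of an aryl methyl ynol ether. C1' (para to C4'), C2', C5' and C6' are read as C5, C6, C3 and C4 of methyl coumalate.
Endgame: the peri 5-OMe and three benzyl ethers are cleaved last, and ring C of half 1 is opened (cyclodehydration, Baker-Venkataraman shift) to a 3-aryl-4-methoxybenzoic acid and 6-hydroxy-2,4-dimethoxy-3-methylacetophenone.
Key disconnection: ring B goes back to tri-O-benzyl-8-(methoxyethynyl)apigenin and methyl coumalate (Diels-Alder addition, then loss of CO2), so the crowded C3'-C8'' axis begins as a plain aryl-alkyne bond.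
The ynol ether comes from 8-iodinated tri-O-benzylapigenin and methoxyethynylzinc chloride (from chloroacetaldehyde dimethyl acetal). The acetophenone comes from 2,6-dimethoxytoluene, whose missing third ring oxygen is added by C-H borylation/oxidation.
Ring order: all three rings of half 2 and ring A of half 1 are bought, ring B of half 1 is built in step 4, and ring C of half 1 is closed in step 10.

Key step: step 4

Assumption: the target SMILES gives no configuration for the C3'-C8'' axis, so the biaryl is planned as a racemate.
Locants: plain and single-primed numbers belong to half 1, double- and triple-primed numbers to half 2. Single flavones are named with their own plain locants.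

Step 1
Reactants: 1 apigenin
Product: 2 tri-O-benzylapigenin
Conditions: BnBr (4.5 equiv), K2CO3 (6 equiv), DMF, 70 °C
Reagents that add atoms: benzyl bromide, BrCc1ccccc1
Why: Threefold Williamson etherification, in which the hydrogen-bonded 5-OH reacts last (hence excess BnBr and heat) and carbonate is too weak a base to open the pyrone ring.

Step 2
Reactants: 2 tri-O-benzylapigenin
Product: 3 tri-O-benzyl-8-iodoapigenin
Conditions: I2 (1.05 equiv), AgO2CCF3 (1.05 equiv), CH2Cl2, 0 °C to rt, dark
Reagents that add atoms: iodine, [I][I]
Why: Electrophilic aromatic iodination should pick ring A, the ring with three oxygen donors, and in fully O-alkylated 5,7-dioxygenated flavones attack goes to C8, which is flanked by the small ring oxygen and 7-OBn, rather than to C6, which is wedged between two benzyloxy groups.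

Step 3
Reactants: 3 tri-O-benzyl-8-iodoapigenin; 4 chloroacetaldehyde dimethyl acetal
Product: 7 tri-O-benzyl-8-(methoxyethynyl)apigenin, via lithium methoxyacetylide 5 (not isolated), via methoxyethynylzinc chloride 6 (not isolated)
Conditions: 4 (2.5 equiv), LiNEt2 (3 equiv per 4, from n-BuLi and Et2NH), THF, 0 °C; ZnCl2 (2 equiv per 4), THF, 0 °C; then 3, Pd(PPh3)4 (5 mol%), THF, rt to 45 °C; pH 8 work-up, Et3N-deactivated SiO2
Reagents that add atoms: none
Why: Three equivalents of LiNEt2 strip MeOH and HCl from 4 and deprotonate the resulting methoxyacetylene, ZnCl2 turns the acetylide into a reagent too mild to attack the chromone, and the Negishi coupling of alkoxyethynylzinc halides with aryl iodides at zerovalent palladium is established chemistry in which the slim sp nucleophile should cope with the two ortho substituents of 3.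

Step 4
Reactants: 7 tri-O-benzyl-8-(methoxyethynyl)apigenin; 8 methyl coumalate
Product: 10 methyl 4-methoxy-3-(tri-O-benzylapigenin-8-yl)benzoate, via bridged lactone 9 (not isolated)
Conditions: 8 (3 equiv, freshly sublimed), dry degassed toluene (0.5 M), sealed tube, 120 °C
Reagents that add atoms: none
Why: This is an inverse-electron-demand Diels-Alder reaction in which the oxygen lone pair of 7 raises the alkyne HOMO and puts its largest coefficient on the aryl-bearing carbon, so this carbon bonds ahead of its partner to C6 of 8, the diene terminus conjugated with both the ester and the lactone carbonyl, while the methoxy-bearing carbon closes onto C3. The new six-membered carbocycle is closed by this intermolecular, one-step but markedly unsymmetrical (4+2) cycloaddition to give bridged lactone 9, and a retro-(4+2) loss of CO2 from 9, driven by aromatisation, should deliver benzene ring B with the new bonds C2'-C3' and C4'-C5'. The closest known reaction type is the cycloaddition/decarboxylation of methyl coumalate with electron-rich alkynes and ketene acetals, which gives benzoates that carry the donor para to the ester. No stereocentre remains, since both bridgeheads of 9 become sp2 carbons and the C3'-C8'' axis forms as a racemate. The selectivity needed is orientation, and the complementary polarity of the partners (donor oxygen on one alkyne carbon, acceptor groups focused on C6 of the pyrone) should place the ester para to OMe and meta to the flavonyl group, with the electron-poor C2''=C3'' bond and the benzyl ethers as bystanders. Because the O-alkyl group is methyl, the retro-ene fragmentation to a ketene and an alkene that limits ethyl and tert-butyl ynol ethers is not open to 7, so the temperature is affordable provided 8 is free of coumalic acid and water, which would add across the triple bond.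

Step 5
Reactants: 10 methyl 4-methoxy-3-(tri-O-benzylapigenin-8-yl)benzoate
Product: 11 4-methoxy-3-(tri-O-benzylapigenin-8-yl)benzoic acid
Conditions: LiOH·H2O (5 equiv), THF/MeOH/H2O, 45 °C; then 1 M HCl to pH 3
Reagents that add atoms: lithium hydroxide, [Li+].[OH-]
Why: Ester saponification at a benzoate remote from the biaryl axis, with benzyl ethers inert and a flavone ring that opens only in hot concentrated alkali and would reclose on acidification.

Step 6
Reactants: 12 2,6-dimethoxytoluene
Product: 14 3,5-dimethoxy-4-methylphenol, via aryl pinacol boronate 13 (not isolated)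
Conditions: [Ir(OMe)(cod)]2 (1.5 mol%), dtbpy (3 mol%), B2pin2 (1 equiv), THF, 80 °C; then 30% H2O2, aq NaOH, 0 °C; 1 M HCl
Reagents that add atoms: hydrogen peroxide, OO
Why: Sterically governed iridium-catalysed C-H borylation of a 1,2,3-trisubstituted arene goes to the only C-H without an ortho neighbour (para to the methyl group), and oxidation of the C-B bond by 1,2-aryl shift to oxygen installs the third oxygen of the phloroglucinol pattern at a site that electrophilic substitution of 12 cannot reach.

Step 7
Reactants: 14 3,5-dimethoxy-4-methylphenol
Product: 16 6-hydroxy-2,4-dimethoxy-3-methylacetophenone, via aryl acetate 15 (not isolated)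
Conditions: Ac2O (1.2 equiv), BF3·OEt2 (3 equiv), ClCH2CH2Cl, 0 to 70 °C; then aq MeOH, 60 °C
Reagents that add atoms: acetic anhydride, CC(=O)OC(C)=O
Why: O-Acetylation followed by BF3-promoted Fries rearrangement can give only one hydroxy ketone, because the para position is blocked by the methyl group and the two ortho positions are equivalent by symmetry.

Step 8
Reactants: 11 4-methoxy-3-(tri-O-benzylapigenin-8-yl)benzoic acid; 16 6-hydroxy-2,4-dimethoxy-3-methylacetophenone
Product: 17 2-acetyl-3,5-dimethoxy-4-methylphenyl 4-methoxy-3-(tri-O-benzylapigenin-8-yl)benzoate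
Conditions: DCC (1.3 equiv), DMAP (0.2 equiv), CH2Cl2, 0 °C to rt
Reagents that add atoms: none
Why: Steglich esterification, in which the carboxyl group of 11 is unhindered and acyl transfer through the acylpyridinium ion overcomes the hydrogen-bonded phenol of 16.

Step 9
Reactants: 17 2-acetyl-3,5-dimethoxy-4-methylphenyl 4-methoxy-3-(tri-O-benzylapigenin-8-yl)benzoate
Product: 18 1-(6-hydroxy-2,4-dimethoxy-3-methylphenyl)-3-[4-methoxy-3-(tri-O-benzylapigenin-8-yl)phenyl]propane-1,3-dione
Conditions: LiN(SiMe3)2 (3 equiv), THF, -78 to 0 °C; 1 M HCl
Reagents that add atoms: none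
Why: Baker-Venkataraman rearrangement, in which the methyl ketone enolate attacks the neighbouring aryl ester through a six-membered transition state and the O-to-C acyl shift is driven by formation of the phenoxide and diketonate, while the non-nucleophilic amide base spares the flavone of half 2.

Step 10
Reactants: 18 1-(6-hydroxy-2,4-dimethoxy-3-methylphenyl)-3-[4-methoxy-3-(tri-O-benzylapigenin-8-yl)phenyl]propane-1,3-dione
Product: 19 5,7,4'-trimethoxy-6-methyl-3'-(tri-O-benzylapigenin-8-yl)flavone
Conditions: p-TsOH·H2O (0.2 equiv), toluene, 100 °C
Reagents that add atoms: none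
Why: Acid-catalysed cyclodehydration, in which the only free phenol adds to the aroyl carbonyl (6-exo-trig hemiketal) and loss of water gives the 4-pyrone ring C in the single possible sense, any stray loss of a benzyl ether being harmless because all are removed next.

Step 11
Reactants: 19 5,7,4'-trimethoxy-6-methyl-3'-(tri-O-benzylapigenin-8-yl)flavone
Product: 20 taiwanhomoflavone A
Conditions: BCl3 (12 equiv), C6HMe5 (10 equiv), CH2Cl2, -78 to 0 °C; then H2O
Reagents that add atoms: none
Why: Lewis-acid ether cleavage, in which BCl3 removes aryl benzyl ethers at low temperature while pentamethylbenzene traps the benzyl cation away from the phloroglucinol ring, and on warming only the methyl ether peri to the C4 carbonyl is cleaved through a six-membered boron chelate, so the unchelated 7-OMe and 4'-OMe should stay.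

Compound list
1 | apigenin | O=c1cc(-c2ccc(O)cc2)oc2cc(O)cc(O)c12 | starting material
2 | tri-O-benzylapigenin | O=c1cc(-c2ccc(OCc3ccccc3)cc2)oc2cc(OCc3ccccc3)cc(OCc3ccccc3)c12 | intermediate
3 | tri-O-benzyl-8-iodoapigenin | O=c1cc(-c2ccc(OCc3ccccc3)cc2)oc2c(I)c(OCc3ccccc3)cc(OCc3ccccc3)c12 | intermediate
4 | chloroacetaldehyde dimethyl acetal | COC(CCl)OC | starting material
5 | lithium methoxyacetylide | COC#C[Li] | intermediate
6 | methoxyethynylzinc chloride | COC#C[Zn]Cl | intermediate
7 | tri-O-benzyl-8-(methoxyethynyl)apigenin | COC#Cc1c(OCc2ccccc2)cc(OCc2ccccc2)c2c(=O)cc(-c3ccc(OCc4ccccc4)cc3)oc12 | intermediate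
8 | methyl coumalate | COC(=O)c1ccc(=O)oc1 | starting material
9 | methyl 8-methoxy-3-oxo-7-(tri-O-benzylapigenin-8-yl)-2-oxabicyclo[2.2.2]octa-5,7-diene-6-carboxylate (racemic, one enantiomer drawn, bridgeheads tied to each other by the bicycle) | O=C1O[C@H]2C(C(=O)OC)=C[C@@H]1C(OC)=C2c1c(OCc2ccccc2)cc(OCc2ccccc2)c2c(=O)cc(-c3ccc(OCc4ccccc4)cc3)oc12 | intermediate
10 | methyl 4-methoxy-3-(tri-O-benzylapigenin-8-yl)benzoate | COC(=O)c1ccc(OC)c(-c2c(OCc3ccccc3)cc(OCc3ccccc3)c3c(=O)cc(-c4ccc(OCc5ccccc5)cc4)oc23)c1 | intermediate
11 | 4-methoxy-3-(tri-O-benzylapigenin-8-yl)benzoic acid | OC(=O)c1ccc(OC)c(-c2c(OCc3ccccc3)cc(OCc3ccccc3)c3c(=O)cc(-c4ccc(OCc5ccccc5)cc4)oc23)c1 | intermediate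
12 | 2,6-dimethoxytoluene | Cc1c(OC)cccc1OC | starting material
13 | 2-(3,5-dimethoxy-4-methylphenyl)-4,4,5,5-tetramethyl-1,3,2-dioxaborolane | Cc1c(OC)cc(B2OC(C)(C)C(C)(C)O2)cc1OC | intermediate
14 | 3,5-dimethoxy-4-methylphenol | Cc1c(OC)cc(O)cc1OC | intermediate
15 | 3,5-dimethoxy-4-methylphenyl acetate | CC(=O)Oc1cc(OC)c(C)c(OC)c1 | intermediate
16 | 6-hydroxy-2,4-dimethoxy-3-methylacetophenone | CC(=O)c1c(O)cc(OC)c(C)c1OC | intermediate
17 | 2-acetyl-3,5-dimethoxy-4-methylphenyl 4-methoxy-3-(tri-O-benzylapigenin-8-yl)benzoate | CC(=O)c1c(OC(=O)c2ccc(OC)c(-c3c(OCc4ccccc4)cc(OCc4ccccc4)c4c(=O)cc(-c5ccc(OCc6ccccc6)cc5)oc34)c2)cc(OC)c(C)c1OC | intermediate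
18 | 1-(6-hydroxy-2,4-dimethoxy-3-methylphenyl)-3-[4-methoxy-3-(tri-O-benzylapigenin-8-yl)phenyl]propane-1,3-dione | COc1cc(O)c(C(=O)CC(=O)c2ccc(OC)c(-c3c(OCc4ccccc4)cc(OCc4ccccc4)c4c(=O)cc(-c5ccc(OCc6ccccc6)cc5)oc34)c2)c(OC)c1C | intermediate
19 | 5,7,4'-trimethoxy-6-methyl-3'-(tri-O-benzylapigenin-8-yl)flavone | COc1ccc(-c2cc(=O)c3c(OC)c(C)c(OC)cc3o2)cc1-c1c(OCc2ccccc2)cc(OCc2ccccc2)c2c(=O)cc(-c3ccc(OCc4ccccc4)cc3)oc12 | intermediate
20 | taiwanhomoflavone A | COc1ccc(-c2cc(=O)c3c(O)c(C)c(OC)cc3o2)cc1-c1c(O)cc(O)c2c(=O)cc(-c3ccc(O)cc3)oc12 | target

Total step count: 11.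
Longest linear sequence: 9 steps (steps 1 to 5 and 8 to 11, from apigenin). The acetophenone branch (steps 6 and 7) joins at step 8.

Steps most likely to fail

Step 4. The aryl-bearing alkyne carbon lies between 7-OBn and the pyrone oxygen, so the cycloaddition may be slow. Thermal self-dimerisation of the coumalate, addition of adventitious acid or water across the triple bond, or partial loss of orientation could then take over. The fallback sets out from 3 and comes back at 10. It is a Suzuki-Miyaura coupling of 3 with commercial [2-methoxy-5-(methoxycarbonyl)phenyl]boronic acid (COC(=O)c1ccc(OC)c(B(O)O)c1), using Pd(OAc)2/SPhos and K3PO4 in toluene/H2O at 90 °C. Ring B is then bought instead of built, and no new compound arises on the way (entry F0).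

Step 3. Oxidative addition into the electron-rich, doubly ortho-substituted aryl iodide may lag, which would allow reductive loss of iodine. The amine- and alkoxide-laden zinc solution, the aqueous work-up or silica may also hydrate the ynol ether. The fallback sets out from 5 (made from 4 as in step 3) and 3, and comes back at 7. The acetylide 5 is quenched with Bu3SnCl to give tributyl(methoxyethynyl)stannane F1, which is distilled free of amine and salts. F1 is then joined to 3 by a Stille coupling (Pd2(dba)3, AsPh3, toluene, 70 °C) under neutral, salt-free conditions, with non-aqueous filtration through basic alumina.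

Step 11. One Lewis acid has two tasks here. The peri demethylation may stall in insoluble boron chelates, prolonged warming may start to cleave 7-OMe or 4'-OMe, and untrapped benzyl cation may re-alkylate C6''. The fallback sets out from 19 and comes back at 20. Hydrogenolysis (H2, Pd/C, THF/MeOH, rt) removes the three benzyl groups to give 5-O-methyltaiwanhomoflavone A F2. A separate chelation-controlled demethylation with AlCl3 in MeCN at 60 °C then frees only the 5-OH.

Further compounds
F0 | step 4 | none | none
F1 | step 3 | tributyl(methoxyethynyl)stannane | CCCC[Sn](CCCC)(CCCC)C#COC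
F2 | step 11 | 5-O-methyltaiwanhomoflavone A | COc1ccc(-c2cc(=O)c3c(OC)c(C)c(OC)cc3o2)cc1-c1c(O)cc(O)c2c(=O)cc(-c3ccc(O)cc3)oc12
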